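**Retrosynthetic overview**
- The target is (2R,4'R,8'S)-α-tocomonoenol. The last skeletal bond, C5'–C6', comes from a Cu-catalysed alkyl–alkyl coupling of a chroman-bearing (S)-2-methylalkyl iodide (C1'–C5') with a C6'–C13' Grignard reagent from (R)-citronellol, whose isopropenyl end is rebuilt after ozonolysis.
- The C4' methyl stereocentre comes from Zr-catalysed asymmetric carboalumination–iodination of a C4'=C5' terminal alkene, made from the C4' ester of the key-step product.
- Structural feature: C2 of the dihydropyran ring is a fully substituted ether carbon (O1, C3, CH3, C1'). A Pd–C1' species made by oxypalladation of a 1,1-disubstituted alkene therefore has no β-hydrogen and can only go on to C–C bond formation.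
- This allows O1–C2 (the pyran ring, the only ring formed; the benzene ring is bought) and C1'–C2' to be made in one enantioselective Pd(II) operation from a 2-(3-methylbut-3-enyl)phenol and methyl acrylate.
- The phenol precursor comes from trimethylhydroquinone and methyl vinyl ketone; a cyclic ketal differentiates the two hydroxyl groups so that only the distal one is silylated.

Key step: step 5

Assumption: descriptors are CIP. C8' is S in 22 and 23 only because the C12'=C13' bond raises the C9' branch (spatially it is the 8'R arrangement of α-tocopherol), and C2 is S in 9 but R from 10 onward with no change at the centre. Bn-BOXAX and (NMI)2ZrCl2 are catalysts taken as available, their antipodes chosen to give the configurations drawn. TBS = tert-butyldimethylsilyl.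

**Step 1**
Reactants: 1 2,3,5-trimethylhydroquinone; 2 methyl vinyl ketone
Product: 4 rac-2-methoxy-2,5,7,8-tetramethylchroman-6-ol, via hydroquinone ketone 3 (not isolated)
Conditions: HC(OMe)3, cat. H2SO4, MeOH, 0 °C → rt
Reagents that add atoms: trimethyl orthoformate COC(OC)OC; methanol CO
Why: Acid-catalysed Friedel–Crafts-type conjugate addition of the only free arene CH to the enone, then trapping of the ketone by the neighbouring OH and methanol as a cyclic mixed ketal (orthoformate as water scavenger), should leave only the distal OH free.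

**Step 2**
Reactants: 4 rac-2-methoxy-2,5,7,8-tetramethylchroman-6-ol
Product: 5 rac-6-(TBS-oxy)-2-methoxy-2,5,7,8-tetramethylchroman
Conditions: TBSCl, imidazole, DMF, rt → 40 °C
Reagents that add atoms: tert-butyldimethylsilyl chloride CC(C)(C)[Si](C)(C)Cl
Why: Imidazole-promoted O-silylation of the single free phenol; the ketal is inert to these conditions.

**Step 3**
Reactants: 5 rac-6-(TBS-oxy)-2-methoxy-2,5,7,8-tetramethylchroman
Product: 6 4-[5-(TBS-oxy)-2-hydroxy-3,4,6-trimethylphenyl]butan-2-one (in equilibrium with its cyclic hemiketal)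
Conditions: 1 M aq. HCl, acetone, rt
Reagents that add atoms: water O
Why: Mild acid hydrolysis of the mixed ketal frees the methyl ketone and the ortho phenol, while the aryl silyl ether flanked by two methyl groups should survive dilute acid.

**Step 4**
Reactants: 6 4-[5-(TBS-oxy)-2-hydroxy-3,4,6-trimethylphenyl]butan-2-one
Product: 7 4-(TBS-oxy)-2,3,5-trimethyl-6-(3-methylbut-3-en-1-yl)phenol
Conditions: Ph3PCH3Br (3 equiv), KOtBu (3 equiv), THF, 0 °C → rt
Reagents that add atoms: methyltriphenylphosphonium bromide C[P+](c1ccccc1)(c1ccccc1)c1ccccc1.[Br-]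
Why: Wittig methylenation of the methyl ketone; the extra base converts the phenol into its phenoxide, which opens the hemiketal to the reactive keto form.

**Step 5**
Reactants: 7 4-(TBS-oxy)-2,3,5-trimethyl-6-(3-methylbut-3-en-1-yl)phenol; 8 methyl acrylate
Product: 9 methyl (2E)-4-[(2S)-6-(TBS-oxy)-2,5,7,8-tetramethylchroman-2-yl]but-2-enoate
Conditions: methyl acrylate (5 equiv), Pd(OCOCF3)2 (10 mol %), (S,S)-Bn-BOXAX [(S)-2,2'-bis((4S)-4-benzyl-4,5-dihydrooxazol-2-yl)-1,1'-binaphthyl] (40 mol %), p-benzoquinone (4 equiv), CH2Cl2, rt, 3–4 d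
Reagents that add atoms: none
Why: The cationic Pd(II)–bis(oxazoline) complex binds the 1,1-disubstituted alkene and the neighbouring phenol oxygen adds to its internal carbon in a 6-exo-trig oxypalladation (Wacker-type), which forms O1–C2, closes the dihydropyran ring and places Pd on the former =CH2 carbon (C1'). This neopentyl-type alkylpalladium has no β-hydrogen because C2 carries O1, C3 and CH3, so it inserts methyl acrylate (Heck-type carbopalladation, C1'–C2') and only then undergoes syn β-hydride elimination to the (E)-enoate, with p-benzoquinone returning Pd(0) to Pd(II). The closest known reaction is the enantioselective Pd(II)/BOXAX domino Wacker–Heck cyclisation of 2-(3-methylbut-3-enyl)phenols carrying a para methyl ether with acrylates; here only the remote O-substituent is changed to TBS. The C2 stereocentre is set in the oxypalladation by enantioface discrimination of the alkene inside the axially chiral, C2-symmetric ligand pocket, the ligand antipode being the one that gives the configuration drawn (S by CIP in the enoate). The step needs 6-exo over 7-endo attack, secured by the two-carbon tether and the Markovnikov bias of the 1,1-disubstituted alkene; C–C coupling over elimination, secured by the quaternary C2; and reaction of one oxygen only, secured by the silyl ether on the distal oxygen.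

**Step 6**
Reactants: 9 methyl (2E)-4-[(2S)-6-(TBS-oxy)-2,5,7,8-tetramethylchroman-2-yl]but-2-enoate
Product: 10 methyl 4-[(2R)-6-(TBS-oxy)-2,5,7,8-tetramethylchroman-2-yl]butanoate
Conditions: H2 (1 atm), 10 % Pd/C, EtOAc, rt
Reagents that add atoms: none
Why: Heterogeneous hydrogenation of the conjugated C2'=C3' bond; C2 is untouched and the aryl ether and silyl ether are not hydrogenolysed.

**Step 7**
Reactants: 10 methyl 4-[(2R)-6-(TBS-oxy)-2,5,7,8-tetramethylchroman-2-yl]butanoate
Product: 11 4-[(2R)-6-(TBS-oxy)-2,5,7,8-tetramethylchroman-2-yl]butanal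
Conditions: DIBAL-H (1.1 equiv), CH2Cl2, −78 °C; aq. Rochelle salt
Reagents that add atoms: none
Why: Partial reduction of the methyl ester at low temperature stops at the tetrahedral aluminium hemiacetal, which should give the C4' aldehyde on work-up.

**Step 8**
Reactants: 11 4-[(2R)-6-(TBS-oxy)-2,5,7,8-tetramethylchroman-2-yl]butanal
Product: 12 (2R)-6-(TBS-oxy)-2,5,7,8-tetramethyl-2-(pent-4-en-1-yl)chroman
Conditions: Ph3PCH3Br, KOtBu, THF, 0 °C → rt
Reagents that add atoms: methyltriphenylphosphonium bromide C[P+](c1ccccc1)(c1ccccc1)c1ccccc1.[Br-]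
Why: Wittig methylenation of the unhindered aldehyde gives the C4'=C5' terminal alkene.

**Step 9**
Reactants: 12 (2R)-6-(TBS-oxy)-2,5,7,8-tetramethyl-2-(pent-4-en-1-yl)chroman
Product: 14 (2R)-6-(TBS-oxy)-2-[(4S)-5-iodo-4-methylpentyl]-2,5,7,8-tetramethylchroman, via dimethylalkylalane 13 (not isolated)
Conditions: Me3Al (2 equiv), (+)-(NMI)2ZrCl2 [bis(1-neomenthylindenyl)zirconium dichloride] (5 mol %), MAO (1 equiv), CH2Cl2, 0 °C → rt; excess Me3Al removed in vacuo; I2 (2.5 equiv), THF, 0 °C → rt
Reagents that add atoms: trimethylaluminium C[Al](C)C; iodine II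
Why: Zr-catalysed asymmetric carboalumination (ZACA) adds CH3 to C4' and Al to C5', the alkene face being chosen by the chiral zirconocene (the antipode that gives 2-methylalkylalanes of S configuration), and iodinolysis of the primary C–Al bond does not involve the new centre.

**Step 10**
Reactants: 15 (R)-citronellol
Product: 16 (6R)-8-chloro-2,6-dimethyloct-2-ene
Conditions: PPh3, CCl4, reflux
Reagents that add atoms: carbon tetrachloride ClC(Cl)(Cl)Cl
Why: Appel chlorination of the primary alcohol under neutral conditions leaves the trisubstituted alkene and the remote stereocentre untouched.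

**Step 11**
Reactants: 16 (6R)-8-chloro-2,6-dimethyloct-2-ene
Product: 18 (4R)-6-chloro-4-methylhexan-1-ol, via chloro aldehyde 17 (not isolated)
Conditions: O3, CH2Cl2/MeOH, −78 °C; then NaBH4, −78 °C → rt
Reagents that add atoms: ozone [O-][O+]=O
Why: Ozonolysis of the trisubstituted alkene with reductive borohydride work-up removes the isopropylidene carbons and gives the primary alcohol; the alkyl chloride is inert.

**Step 12**
Reactants: 18 (4R)-6-chloro-4-methylhexan-1-ol
Product: 19 (4R)-6-chloro-4-methylhexyl 4-methylbenzenesulfonate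
Conditions: TsCl, Et3N, cat. DMAP, CH2Cl2, 0 °C → rt
Reagents that add atoms: p-toluenesulfonyl chloride Cc1ccc(cc1)S(Cl)(=O)=O
Why: Standard sulfonylation of the primary alcohol provides a leaving group far more reactive towards organocuprates than the chloride.

**Step 13**
Reactants: 19 (4R)-6-chloro-4-methylhexyl 4-methylbenzenesulfonate
Product: 20 (6R)-8-chloro-2,6-dimethyloct-1-ene
Conditions: CH2=C(CH3)MgBr (2 equiv), CuI (10 mol %), THF, −20 °C → rt
Reagents that add atoms: isopropenylmagnesium bromide CC(=C)[Mg]Br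
Why: Copper-catalysed coupling of an alkenyl Grignard reagent with a primary tosylate installs the isopropenyl end (C12'=C13') chemoselectively, primary chlorides being unreactive under these conditions.

**Step 14**
Reactants: 14 (2R)-6-(TBS-oxy)-2-[(4S)-5-iodo-4-methylpentyl]-2,5,7,8-tetramethylchroman; 20 (6R)-8-chloro-2,6-dimethyloct-1-ene
Product: 22 (2R)-6-(TBS-oxy)-2,5,7,8-tetramethyl-2-[(4R,8S)-4,8,12-trimethyltridec-12-en-1-yl]chroman, via Grignard reagent 21 (not isolated)
Conditions: 20 (1.5 equiv), Mg, THF, reflux; then 14, Li2CuCl4 (5 mol %), THF/NMP, −10 °C → rt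
Reagents that add atoms: none
Why: Copper-catalysed sp3–sp3 coupling of a primary alkyl Grignard reagent with a primary iodide forms C5'–C6' without touching C4' or C8'; the hindered aryl silyl ether and the 1,1-disubstituted alkene are inert.

**Step 15**
Reactants: 22 (2R)-6-(TBS-oxy)-2,5,7,8-tetramethyl-2-[(4R,8S)-4,8,12-trimethyltridec-12-en-1-yl]chroman
Product: 23 (2R)-2,5,7,8-tetramethyl-2-[(4R,8S)-4,8,12-trimethyltridec-12-en-1-yl]chroman-6-ol
Conditions: TBAF (1.5 equiv), AcOH (1.5 equiv), THF, 0 °C → rt, under Ar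
Reagents that add atoms: none
Why: Fluoride cleaves the aryl silyl ether; acetic acid buffering and exclusion of air protect the electron-rich chromanol from oxidation, and the alkene is unaffected.

**Compound list**
1 | 2,3,5-trimethylhydroquinone | Cc1cc(O)c(C)c(C)c1O | starting material
2 | methyl vinyl ketone | CC(=O)C=C | starting material
3 | 4-(2,5-dihydroxy-3,4,6-trimethylphenyl)butan-2-one (in-flask intermediate of step 1) | CC(=O)CCc1c(C)c(O)c(C)c(C)c1O | intermediate
4 | rac-2-methoxy-2,5,7,8-tetramethylchroman-6-ol | COC1(C)CCc2c(C)c(O)c(C)c(C)c2O1 | intermediate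
5 | rac-6-(TBS-oxy)-2-methoxy-2,5,7,8-tetramethylchroman | COC1(C)CCc2c(C)c(O[Si](C)(C)C(C)(C)C)c(C)c(C)c2O1 | intermediate
6 | 4-[5-(TBS-oxy)-2-hydroxy-3,4,6-trimethylphenyl]butan-2-one | CC(=O)CCc1c(C)c(O[Si](C)(C)C(C)(C)C)c(C)c(C)c1O | intermediate
7 | 4-(TBS-oxy)-2,3,5-trimethyl-6-(3-methylbut-3-en-1-yl)phenol | C=C(C)CCc1c(C)c(O[Si](C)(C)C(C)(C)C)c(C)c(C)c1O | intermediate
8 | methyl acrylate | C=CC(=O)OC | starting material
9 | methyl (2E)-4-[(2S)-6-(TBS-oxy)-2,5,7,8-tetramethylchroman-2-yl]but-2-enoate | COC(=O)/C=C/C[C@]1(C)CCc2c(C)c(O[Si](C)(C)C(C)(C)C)c(C)c(C)c2O1 | intermediate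
10 | methyl 4-[(2R)-6-(TBS-oxy)-2,5,7,8-tetramethylchroman-2-yl]butanoate | COC(=O)CCC[C@]1(C)CCc2c(C)c(O[Si](C)(C)C(C)(C)C)c(C)c(C)c2O1 | intermediate
11 | 4-[(2R)-6-(TBS-oxy)-2,5,7,8-tetramethylchroman-2-yl]butanal | O=CCCC[C@]1(C)CCc2c(C)c(O[Si](C)(C)C(C)(C)C)c(C)c(C)c2O1 | intermediate
12 | (2R)-6-(TBS-oxy)-2,5,7,8-tetramethyl-2-(pent-4-en-1-yl)chroman | C=CCCC[C@]1(C)CCc2c(C)c(O[Si](C)(C)C(C)(C)C)c(C)c(C)c2O1 | intermediate
13 | dimethyl{(2S)-2-methyl-5-[(2R)-6-(TBS-oxy)-2,5,7,8-tetramethylchroman-2-yl]pentyl}aluminium (in-flask intermediate of step 9) | C[Al](C)C[C@@H](C)CCC[C@]1(C)CCc2c(C)c(O[Si](C)(C)C(C)(C)C)c(C)c(C)c2O1 | intermediate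
14 | (2R)-6-(TBS-oxy)-2-[(4S)-5-iodo-4-methylpentyl]-2,5,7,8-tetramethylchroman | IC[C@@H](C)CCC[C@]1(C)CCc2c(C)c(O[Si](C)(C)C(C)(C)C)c(C)c(C)c2O1 | intermediate
15 | (R)-citronellol | C[C@H](CCC=C(C)C)CCO | starting material
16 | (6R)-8-chloro-2,6-dimethyloct-2-ene | C[C@H](CCC=C(C)C)CCCl | intermediate
17 | (4R)-6-chloro-4-methylhexanal (in-flask intermediate of step 11) | C[C@H](CCC=O)CCCl | intermediate
18 | (4R)-6-chloro-4-methylhexan-1-ol | C[C@H](CCCO)CCCl | intermediate
19 | (4R)-6-chloro-4-methylhexyl 4-methylbenzenesulfonate | C[C@H](CCCOS(=O)(=O)c1ccc(C)cc1)CCCl | intermediate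
20 | (6R)-8-chloro-2,6-dimethyloct-1-ene | C[C@H](CCCC(C)=C)CCCl | intermediate
21 | [(3R)-3,7-dimethyloct-7-en-1-yl]magnesium chloride (in-flask intermediate of step 14) | C[C@H](CCCC(C)=C)CC[Mg]Cl | intermediate
22 | (2R)-6-(TBS-oxy)-2,5,7,8-tetramethyl-2-[(4R,8S)-4,8,12-trimethyltridec-12-en-1-yl]chroman | C=C(C)CCC[C@@H](C)CCC[C@@H](C)CCC[C@]1(C)CCc2c(C)c(O[Si](C)(C)C(C)(C)C)c(C)c(C)c2O1 | intermediate
23 | (2R)-2,5,7,8-tetramethyl-2-[(4R,8S)-4,8,12-trimethyltridec-12-en-1-yl]chroman-6-ol | C=C(C)CCC[C@@H](C)CCC[C@@H](C)CCC[C@]1(C)CCc2c(C)c(O)c(C)c(C)c2O1 | target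

**Step count:** 15 steps in total. The longest linear sequence is 11 steps (steps 1–9, 14, 15, from trimethylhydroquinone); the side-chain branch is steps 10–13.

**Steps most likely to fail**

Step 5. Capture of the hindered C1'–Pd intermediate by the acrylate is slow (a multi-day reaction), so catalyst decay, background unligated cyclisation that erodes enantioface selectivity, or oxidative degradation of the silyl-protected hydroquinone by the quinone oxidant may limit conversion and optical purity. The fallback keeps the oxypalladation but changes the trapping event to CO insertion and builds C3'–C5' afterwards. It sets out from 7: Pd(OCOCF3)2, (S,S)-Bn-BOXAX and p-benzoquinone under CO (1 atm) in MeOH at rt (domino Wacker–carbonylation) should give methyl 2-[(2S)-6-(TBS-oxy)-2,5,7,8-tetramethylchroman-2-yl]acetate F1. Reduction with LiAlH4 in THF at 0 °C should give 2-[(2S)-6-(TBS-oxy)-2,5,7,8-tetramethylchroman-2-yl]ethanol F2. TsCl/Et3N/DMAP should give 2-[(2S)-6-(TBS-oxy)-2,5,7,8-tetramethylchroman-2-yl]ethyl 4-methylbenzenesulfonate F3. Coupling with allylmagnesium bromide and cat. Li2CuCl4 in THF at −20 °C comes back to the route at 12.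

Step 9. Incomplete facial selectivity in the methylzirconation of an unbiased terminal alkene would leave the C4' epimer, a remote diastereomer that cannot be expected to separate at any later stage. The fallback sets C4' by auxiliary-controlled enolate methylation, where the minor diastereomer is removable by chromatography. It sets out from 12:
- Hydroboration with 9-BBN and oxidation with NaBO3 should give 5-[(2R)-6-(TBS-oxy)-2,5,7,8-tetramethylchroman-2-yl]pentan-1-ol F4.
- TEMPO/PhI(OAc)2 in MeCN/H2O should give 5-[(2R)-6-(TBS-oxy)-2,5,7,8-tetramethylchroman-2-yl]pentanoic acid F5.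
- Pivaloyl chloride/Et3N, then lithiated (4S)-4-benzyloxazolidin-2-one, should give (4S)-4-benzyl-3-{5-[(2R)-6-(TBS-oxy)-2,5,7,8-tetramethylchroman-2-yl]pentanoyl}oxazolidin-2-one F6.
- NaHMDS, then MeI, in THF at −78 °C (Evans alkylation, methyl delivered anti to the benzyl group of the chelated Z-enolate) should give (4S)-4-benzyl-3-{(2S)-2-methyl-5-[(2R)-6-(TBS-oxy)-2,5,7,8-tetramethylchroman-2-yl]pentanoyl}oxazolidin-2-one F7.
- LiBH4 in THF/MeOH should give (2S)-2-methyl-5-[(2R)-6-(TBS-oxy)-2,5,7,8-tetramethylchroman-2-yl]pentan-1-ol F8.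
- I2/PPh3/imidazole comes back to the route at 14.

Step 14. Halogen–metal exchange and β-hydride pathways at copper may divert the β-branched iodide to reduction, elimination or homocoupling, and Grignard formation from the primary chloride may be sluggish. The fallback replaces the organometallic coupling by sulfone-anion alkylation and reductive desulfonylation. It sets out from 20: PhSO2Na with cat. NaI in DMF at 80 °C should give {[(3R)-3,7-dimethyloct-7-en-1-yl]sulfonyl}benzene F9. Deprotonation with n-BuLi in THF/DMPU at −78 °C and alkylation with 14 should give the C6'-phenylsulfonyl derivative of 22 (epimers at C6'; C2, C4' and C8' arranged as in 22) F10. Na(Hg)/Na2HPO4 in MeOH/THF at −20 °C comes back to the route at 22.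

**Further compounds**
F1 | step 5 | methyl 2-[(2S)-6-(TBS-oxy)-2,5,7,8-tetramethylchroman-2-yl]acetate | COC(=O)C[C@]1(C)CCc2c(C)c(O[Si](C)(C)C(C)(C)C)c(C)c(C)c2O1
F2 | step 5 | 2-[(2S)-6-(TBS-oxy)-2,5,7,8-tetramethylchroman-2-yl]ethanol | OCC[C@]1(C)CCc2c(C)c(O[Si](C)(C)C(C)(C)C)c(C)c(C)c2O1
F3 | step 5 | 2-[(2S)-6-(TBS-oxy)-2,5,7,8-tetramethylchroman-2-yl]ethyl 4-methylbenzenesulfonate | Cc1ccc(cc1)S(=O)(=O)OCC[C@]1(C)CCc2c(C)c(O[Si](C)(C)C(C)(C)C)c(C)c(C)c2O1
F4 | step 9 | 5-[(2R)-6-(TBS-oxy)-2,5,7,8-tetramethylchroman-2-yl]pentan-1-ol | OCCCCC[C@]1(C)CCc2c(C)c(O[Si](C)(C)C(C)(C)C)c(C)c(C)c2O1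
F5 | step 9 | 5-[(2R)-6-(TBS-oxy)-2,5,7,8-tetramethylchroman-2-yl]pentanoic acid | OC(=O)CCCC[C@]1(C)CCc2c(C)c(O[Si](C)(C)C(C)(C)C)c(C)c(C)c2O1
F6 | step 9 | (4S)-4-benzyl-3-{5-[(2R)-6-(TBS-oxy)-2,5,7,8-tetramethylchroman-2-yl]pentanoyl}oxazolidin-2-one | O=C(CCCC[C@]1(C)CCc2c(C)c(O[Si](C)(C)C(C)(C)C)c(C)c(C)c2O1)N1[C@@H](Cc2ccccc2)COC1=O
F7 | step 9 | (4S)-4-benzyl-3-{(2S)-2-methyl-5-[(2R)-6-(TBS-oxy)-2,5,7,8-tetramethylchroman-2-yl]pentanoyl}oxazolidin-2-one | O=C([C@@H](C)CCC[C@]1(C)CCc2c(C)c(O[Si](C)(C)C(C)(C)C)c(C)c(C)c2O1)N1[C@@H](Cc2ccccc2)COC1=O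
F8 | step 9 | (2S)-2-methyl-5-[(2R)-6-(TBS-oxy)-2,5,7,8-tetramethylchroman-2-yl]pentan-1-ol | OC[C@@H](C)CCC[C@]1(C)CCc2c(C)c(O[Si](C)(C)C(C)(C)C)c(C)c(C)c2O1
F9 | step 14 | {[(3R)-3,7-dimethyloct-7-en-1-yl]sulfonyl}benzene | C[C@H](CCCC(C)=C)CCS(=O)(=O)c1ccccc1
F10 | step 14 | C6'-phenylsulfonyl derivative of 22 (epimers at C6') | C=C(C)CCC[C@@H](C)CC(C[C@@H](C)CCC[C@]1(C)CCc2c(C)c(O[Si](C)(C)C(C)(C)C)c(C)c(C)c2O1)S(=O)(=O)c1ccccc1
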